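The vessel is closed, stirred and isothermal, and its contents are the ash run itself, followed so far and now asked about at a later time.

| flask | starting material | partner | free catalyst | remark | time |
|---|---|---|---|---|---|
| ash | 0.10 M | 0.70 equiv | 0.1 mol% | the very flask that is asked about, followed so far |  |
| flask | 0.10 M | 0.700 equiv | 0.1 mol% |  | 8.0 d |

ash run (percent of the starting material charged)

| time / h | product / % | starting material / % |
|---|---|---|
| 25.0 | 30.0 | 70.8 |
| 48.0 | 39.2 | 63.2 |
| 72.0 | 43.8 | 58.5 |
| 96.0 | 44.4 | 53.9 |
| 120 | 48.2 | 51.8 |
| 144 | 48.3 | 51.4 |

(readings scatter by 1 percentage point)

- removed product is counted in
- what was read earlier has a scatter of 1 percentage point, one standard deviation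
- additions bring no volume worth counting

- summer: change nothing and wait 8.0 d more
- midnight: at 8.0 d add partner, 50.0% of the amount charged, then wait 8.0 d
- spring: at 8.0 d take out 90% of the product then present, then wait 8.0 d
- dusk: at 8.0 d add free catalyst, 100% of the amount charged, then wait 8.0 d

- product, in percent of the starting material first charged, at 8.0 d
- what to do for the largest gain in product; "none" if nothing gains more than 2 percentage points (summer / midnight / spring / dusk / none)
- product present, with what was taken out counted in, in percent of the starting material first charged, after summer
- product present, with what was taken out counted in, in percent of the starting material first charged, after dusk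

Partner is the limiting reagent by charge, at 0.70 equiv, yet the ash readings slow near 48.3% of product at 144 h, so I ask how much working catalyst is left. I divide mass action out by defining a dose: the logarithm of [starting material]/[partner], taken against the same ratio at the charge, over the charged excess of starting material above partner. For one step first order in each, this dose grows with working catalyst and time. Taking partner used as equal to product, it reads 6.76 M⁻¹ at 25.0 h, 14.0 M⁻¹ at 96.0 h and 17.0 M⁻¹ at 144 h. The activity share, the dose gained per hour over the late stretch divided by that over the first stretch, is 0.238, a reading under a scatter of 1 percentage point per point.

Now I turn the question round and ask what would let added partner beat added catalyst. Still taking partner used as equal to product, and starting from the 144 h reading, I reckon that midnight multiplies [partner] by 2.61. If the fresh charge works as the first did, I reckon that dusk multiplies the rate by 5.21. On this reckoning midnight would need a share above 0.620, and this flask reads 0.238, lower than that, so I commit to dusk.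

The forecast gives 49.2% now, dusk as the best move, 49.8% after summer and 60% after dusk, saying “I favour catalyst death”. The flask gives 51.7% now, 56.0% after summer and 64.0% after dusk, and the best move is dusk.

    partner + free catalyst → catalyst intermediate A (k = 0.870 M⁻¹ s⁻¹)
    starting material + catalyst intermediate A → catalyst intermediate B (k = 0.120 M⁻¹ s⁻¹)
    catalyst intermediate B ⇌ catalyst intermediate C (K = 14.0, k = 3.60 s⁻¹)
    catalyst intermediate C → free catalyst + product (k = 0.460 s⁻¹)
    2 free catalyst → spent catalyst (k = 0.820 M⁻¹ s⁻¹)
    partner ⇌ dormant form (K = 2.00, k = 3.40 × 10⁻⁴ s⁻¹)

In this flask, with the share read at 0.238 against 0.620, dusk gains 12 points and midnight 8.8 points. Of the neighbour charged with 0.06 mol% of free catalyst I have the end point, so I reckon a whole-run form of the share, with the first-stretch dose rate scaled to its loading. The flask then reads 0.393 and the neighbour 0.522, higher. Its product at 192 h stands at 47.4%.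

(All runs are simulated for an exercise; noise was put on by code.)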